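The target is disconnected to a hexa-aldehyde in which the six hydroxyls at ring A C2/C6, ring B C3/C5 and ring D C3/C5 are still formyl groups. These positions flank the three most crowded ether carbons (A C1, B C4, D C4), so each formyl pair first activates a fluoride at that carbon for phenoxide displacement. The chain is assembled by three such displacements and one CuI-catalysed coupling at ring C C2. One sixfold Baeyer–Villiger (Dakin) oxidation then converts all six formyls to hydroxyls, and O-demethylation of rings A, C and E completes the target.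

Key step: step 13

Remark: the target has no stereocentres, so no SMILES carries stereodescriptors. Rings are lettered A to E from the 2,4,6-trihydroxyphenoxy end to the 3,4,5-trihydroxyphenoxy end. 2-Hydroxy-4,6-dimethoxybenzaldehyde is taken as the commercial source of ring C.

Step 1
Reactants: 1 1-bromo-4-fluorobenzene
Product: 3 5-bromo-2-fluorobenzene-1,3-dicarbaldehyde, via lithium hemiaminal alkoxide 2 (not isolated)
Conditions: LDA, THF, −78 °C; DMF (1 equiv); LDA, −78 °C; DMF; aq. HCl, −78 °C to rt
Reagents that add atoms: DMF, CN(C)C=O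
Why: Directed ortho-lithiation/formylation: LDA removes the acidic proton next to fluorine, DMF traps that position as the lithium α-amino alkoxide 2, which masks the first formyl while a second LDA charge metalates the other fluorine-flanked position for a second DMF quench, and acid work-up should release both aldehydes.

Step 2
Reactants: 3 5-bromo-2-fluorobenzene-1,3-dicarbaldehyde; 4 3,4,5-trimethoxyphenol
Product: 5 5-bromo-2-(3,4,5-trimethoxyphenoxy)benzene-1,3-dicarbaldehyde
Conditions: K2CO3, DMF, rt
Reagents that add atoms: none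
Why: Nucleophilic aromatic substitution: the fluoride sits between two ortho formyl groups that stabilise the Meisenheimer adduct, so the electron-rich phenoxide should displace it at room temperature while the unactivated bromide is untouched.

Step 3
Reactants: 6 2-hydroxy-4,6-dimethoxybenzaldehyde
Product: 7 2-(allyloxy)-4,6-dimethoxybenzaldehyde
Conditions: allyl bromide, K2CO3, DMF, 50 °C
Reagents that add atoms: allyl bromide, C=CCBr
Why: Williamson ether synthesis on a phenol whose only competing site is a non-enolisable aldehyde; the allyl group is chosen because it survives the later base and CuI steps and is removable without touching aldehydes.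

Step 4
Reactants: 7 2-(allyloxy)-4,6-dimethoxybenzaldehyde
Product: 9 2-(allyloxy)-4,6-dimethoxyphenol, via aryl formate 8 (not isolated)
Conditions: 30% H2O2, H2SO4 (cat.), MeOH, rt
Reagents that add atoms: hydrogen peroxide, OO
Why: Acid-catalysed Dakin oxidation: the 2,4,6-trioxygenated aryl group migrates readily to oxygen, the formate 8 is methanolysed in the same pot, and H2O2 under these conditions should not epoxidise the allyl ether.

Step 5
Reactants: 5 5-bromo-2-(3,4,5-trimethoxyphenoxy)benzene-1,3-dicarbaldehyde; 9 2-(allyloxy)-4,6-dimethoxyphenol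
Product: 10 5-[2-(allyloxy)-4,6-dimethoxyphenoxy]-2-(3,4,5-trimethoxyphenoxy)benzene-1,3-dicarbaldehyde
Conditions: CuI (10 mol%), picolinic acid (20 mol%), K3PO4, DMSO, 80 °C, Ar
Reagents that add atoms: none
Why: Ullmann-type diaryl ether coupling with a ligand system suited to di-ortho-substituted phenols; the bromide is unhindered and made electron-poor by two meta formyl groups, and the hindered phenoxide should not exchange the aryloxy group at ring D C4 at this temperature.

Step 6
Reactants: 10 5-[2-(allyloxy)-4,6-dimethoxyphenoxy]-2-(3,4,5-trimethoxyphenoxy)benzene-1,3-dicarbaldehyde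
Product: 11 5-(2-hydroxy-4,6-dimethoxyphenoxy)-2-(3,4,5-trimethoxyphenoxy)benzene-1,3-dicarbaldehyde
Conditions: Pd(PPh3)4 (5 mol%), p-toluenesulfinic acid, THF/MeOH, rt
Reagents that add atoms: none
Why: Tsuji–Trost deallylation: Pd(PPh3)4 ionises the allyl aryl ether and the sulfinate captures the π-allyl fragment as a sulfone, a soft scavenger that does not react with aldehydes or the activated diaryl ether.

Step 7
Reactants: 12 4-fluoroanisole
Product: 14 2-fluoro-5-methoxybenzene-1,3-dicarbaldehyde, via lithium hemiaminal alkoxide 13 (not isolated)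
Conditions: n-BuLi, PMDTA, THF, −78 °C; DMF (1 equiv); n-BuLi, PMDTA, −78 °C; DMF; aq. HCl, −78 °C to rt
Reagents that add atoms: DMF, CN(C)C=O
Why: Directed ortho-lithiation/formylation: PMDTA-complexed n-BuLi deprotonates the most acidic C–H next to fluorine instead of the methoxy-coordinated site, the first formyl is held as the α-amino alkoxide 13 during the second metalation at the other fluorine-flanked position, and acid work-up should give the dialdehyde.

Step 8
Reactants: 14 2-fluoro-5-methoxybenzene-1,3-dicarbaldehyde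
Product: 15 2-fluoro-5-hydroxybenzene-1,3-dicarbaldehyde
Conditions: BBr3, CH2Cl2, −78 to 0 °C; ice water
Reagents that add atoms: none
Why: Lewis acid ether cleavage: BBr3 complexes the methoxy oxygen and bromide attacks the methyl group, a demethylation that hydroxy- and fluoro-benzaldehydes tolerate at low temperature.

Step 9
Reactants: 15 2-fluoro-5-hydroxybenzene-1,3-dicarbaldehyde
Product: 16 5-(allyloxy)-2-fluorobenzene-1,3-dicarbaldehyde
Conditions: allyl bromide (3 equiv), K2CO3, MeCN, rt
Reagents that add atoms: allyl bromide, C=CCBr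
Why: Williamson ether synthesis: the para-oxido group deactivates the phenoxide's own fluoride, and the weakly nucleophilic phenoxide should be captured by excess allyl bromide much faster than it can displace fluoride from the product.

Step 10
Reactants: 11 5-(2-hydroxy-4,6-dimethoxyphenoxy)-2-(3,4,5-trimethoxyphenoxy)benzene-1,3-dicarbaldehyde; 16 5-(allyloxy)-2-fluorobenzene-1,3-dicarbaldehyde
Product: 17 5-(allyloxy)-2-{2-[3,5-diformyl-4-(3,4,5-trimethoxyphenoxy)phenoxy]-3,5-dimethoxyphenoxy}benzene-1,3-dicarbaldehyde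
Conditions: K2CO3, DMF, rt
Reagents that add atoms: none
Why: Nucleophilic aromatic substitution: the ring C phenoxide attacks ring B C4, where fluoride between two formyl groups is a far better leaving group than the aryloxy group at ring D C4, and the allyl ether keeps ring B from acting as a nucleophile.

Step 11
Reactants: 17 5-(allyloxy)-2-{2-[3,5-diformyl-4-(3,4,5-trimethoxyphenoxy)phenoxy]-3,5-dimethoxyphenoxy}benzene-1,3-dicarbaldehyde
Product: 18 2-{2-[3,5-diformyl-4-(3,4,5-trimethoxyphenoxy)phenoxy]-3,5-dimethoxyphenoxy}-5-hydroxybenzene-1,3-dicarbaldehyde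
Conditions: Pd(PPh3)4 (5 mol%), p-toluenesulfinic acid, THF/MeOH, rt
Reagents that add atoms: none
Why: Tsuji–Trost deallylation as in step 6, run under neutral to mildly acidic conditions at room temperature so that the four aldehydes and both activated diaryl ethers are left alone.

Step 12
Reactants: 18 2-{2-[3,5-diformyl-4-(3,4,5-trimethoxyphenoxy)phenoxy]-3,5-dimethoxyphenoxy}-5-hydroxybenzene-1,3-dicarbaldehyde; 14 2-fluoro-5-methoxybenzene-1,3-dicarbaldehyde
Product: 19 2-{4-[2-(3,5-diformyl-4-(3,4,5-trimethoxyphenoxy)phenoxy)-3,5-dimethoxyphenoxy]-3,5-diformylphenoxy}-5-methoxybenzene-1,3-dicarbaldehyde (pentamer hexa-aldehyde)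
Conditions: Cs2CO3, DMF, 40 °C
Reagents that add atoms: none
Why: Nucleophilic aromatic substitution: the unhindered ring B phenoxide displaces the doubly formyl-activated fluoride of 14, which is the only fluoride present, so neither partner can oligomerise.

Step 13
Reactants: 19 pentamer hexa-aldehyde
Product: 21 2-{4-[2-(3,5-dihydroxy-4-(3,4,5-trimethoxyphenoxy)phenoxy)-3,5-dimethoxyphenoxy]-3,5-dihydroxyphenoxy}-5-methoxybenzene-1,3-diol (pentamer hexaphenol), via hexaformate 20 (not isolated)
Conditions: mCPBA (9 equiv), CH2Cl2, 0 °C to rt; aq. Na2S2O3 wash; then K2CO3 (cat.), MeOH, 0 °C, Ar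
Reagents that add atoms: mCPBA, OOC(=O)c1cccc(Cl)c1
Why: The peracid adds to each formyl carbon to give a Criegee adduct, the aryl group shifts from carbon to the peroxide oxygen as 3-chlorobenzoate leaves, and mild methanolysis of the six aryl formates in 20 frees the six phenols. The closest known reaction type is the Baeyer–Villiger (Dakin) oxidation of ortho-aryloxybenzaldehydes to ortho-aryloxyphenols, run here at six sites of one molecule. No ring is closed and no stereocentre is formed. The step needs aryl migration to beat hydride migration at all six sites; the diaryl-ether oxygen ortho to every formyl (at A C1, B C4 and D C4) stabilises the migrating carbon, and each oxidation removes an electron-withdrawing formyl from its ring, so the second migration on a ring should be no harder than the first. The electron-rich rings C and E are protected from over-oxidation because the new phenols stay masked as formates while peracid is present, and the oxidant is destroyed before the formates are cleaved under argon.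

Step 14
Reactants: 21 pentamer hexaphenol
Product: 22 2-{4-[2-(3,5-dihydroxy-4-(3,4,5-trihydroxyphenoxy)phenoxy)-3,5-dihydroxyphenoxy]-3,5-dihydroxyphenoxy}benzene-1,3,5-triol (CNP0227069.0)
Conditions: BBr3 (excess), CH2Cl2, −78 °C to rt; MeOH then H2O; reversed-phase purification under Ar
Reagents that add atoms: none
Why: Global Lewis acid O-demethylation: BBr3 cleaves the six aryl methyl ethers on rings A, C and E by bromide attack at methyl, whereas the four diaryl ether bonds offer no such site and should stay intact.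

Compound list
1 | 1-bromo-4-fluorobenzene | Fc1ccc(Br)cc1 | starting material
2 | lithium (5-bromo-2-fluorophenyl)(dimethylamino)methanolate | CN(C)C([O-])c1cc(Br)ccc1F.[Li+] | intermediate
3 | 5-bromo-2-fluorobenzene-1,3-dicarbaldehyde | O=Cc1cc(Br)cc(C=O)c1F | intermediate
4 | 3,4,5-trimethoxyphenol | COc1cc(O)cc(OC)c1OC | starting material
5 | 5-bromo-2-(3,4,5-trimethoxyphenoxy)benzene-1,3-dicarbaldehyde | COc1cc(Oc2c(C=O)cc(Br)cc2C=O)cc(OC)c1OC | intermediate
6 | 2-hydroxy-4,6-dimethoxybenzaldehyde | COc1cc(O)c(C=O)c(OC)c1 | starting material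
7 | 2-(allyloxy)-4,6-dimethoxybenzaldehyde | C=CCOc1cc(OC)cc(OC)c1C=O | intermediate
8 | 2-(allyloxy)-4,6-dimethoxyphenyl formate | C=CCOc1cc(OC)cc(OC)c1OC=O | intermediate
9 | 2-(allyloxy)-4,6-dimethoxyphenol | C=CCOc1cc(OC)cc(OC)c1O | intermediate
10 | 5-[2-(allyloxy)-4,6-dimethoxyphenoxy]-2-(3,4,5-trimethoxyphenoxy)benzene-1,3-dicarbaldehyde | C=CCOc1cc(OC)cc(OC)c1Oc1cc(C=O)c(Oc2cc(OC)c(OC)c(OC)c2)c(C=O)c1 | intermediate
11 | 5-(2-hydroxy-4,6-dimethoxyphenoxy)-2-(3,4,5-trimethoxyphenoxy)benzene-1,3-dicarbaldehyde | COc1cc(O)c(Oc2cc(C=O)c(Oc3cc(OC)c(OC)c(OC)c3)c(C=O)c2)c(OC)c1 | intermediate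
12 | 4-fluoroanisole | COc1ccc(F)cc1 | starting material
13 | lithium (dimethylamino)(2-fluoro-5-methoxyphenyl)methanolate | CN(C)C([O-])c1cc(OC)ccc1F.[Li+] | intermediate
14 | 2-fluoro-5-methoxybenzene-1,3-dicarbaldehyde | COc1cc(C=O)c(F)c(C=O)c1 | intermediate
15 | 2-fluoro-5-hydroxybenzene-1,3-dicarbaldehyde | Oc1cc(C=O)c(F)c(C=O)c1 | intermediate
16 | 5-(allyloxy)-2-fluorobenzene-1,3-dicarbaldehyde | C=CCOc1cc(C=O)c(F)c(C=O)c1 | intermediate
17 | 5-(allyloxy)-2-{2-[3,5-diformyl-4-(3,4,5-trimethoxyphenoxy)phenoxy]-3,5-dimethoxyphenoxy}benzene-1,3-dicarbaldehyde | C=CCOc1cc(C=O)c(Oc2cc(OC)cc(OC)c2Oc2cc(C=O)c(Oc3cc(OC)c(OC)c(OC)c3)c(C=O)c2)c(C=O)c1 | intermediate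
18 | 2-{2-[3,5-diformyl-4-(3,4,5-trimethoxyphenoxy)phenoxy]-3,5-dimethoxyphenoxy}-5-hydroxybenzene-1,3-dicarbaldehyde | Oc1cc(C=O)c(Oc2cc(OC)cc(OC)c2Oc2cc(C=O)c(Oc3cc(OC)c(OC)c(OC)c3)c(C=O)c2)c(C=O)c1 | intermediate
19 | pentamer hexa-aldehyde: 2-{4-[2-(3,5-diformyl-4-(3,4,5-trimethoxyphenoxy)phenoxy)-3,5-dimethoxyphenoxy]-3,5-diformylphenoxy}-5-methoxybenzene-1,3-dicarbaldehyde | COc1cc(C=O)c(Oc2cc(C=O)c(Oc3cc(OC)cc(OC)c3Oc3cc(C=O)c(Oc4cc(OC)c(OC)c(OC)c4)c(C=O)c3)c(C=O)c2)c(C=O)c1 | intermediate
20 | pentamer hexaformate: compound 19 with each formyl group replaced by a formyloxy group | COc1cc(OC=O)c(Oc2cc(OC=O)c(Oc3cc(OC)cc(OC)c3Oc3cc(OC=O)c(Oc4cc(OC)c(OC)c(OC)c4)c(OC=O)c3)c(OC=O)c2)c(OC=O)c1 | intermediate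
21 | pentamer hexaphenol: 2-{4-[2-(3,5-dihydroxy-4-(3,4,5-trimethoxyphenoxy)phenoxy)-3,5-dimethoxyphenoxy]-3,5-dihydroxyphenoxy}-5-methoxybenzene-1,3-diol | COc1cc(O)c(Oc2cc(O)c(Oc3cc(OC)cc(OC)c3Oc3cc(O)c(Oc4cc(OC)c(OC)c(OC)c4)c(O)c3)c(O)c2)c(O)c1 | intermediate
22 | CNP0227069.0: 2-{4-[2-(3,5-dihydroxy-4-(3,4,5-trihydroxyphenoxy)phenoxy)-3,5-dihydroxyphenoxy]-3,5-dihydroxyphenoxy}benzene-1,3,5-triol | Oc1cc(O)c(Oc2cc(O)c(Oc3cc(O)cc(O)c3Oc3cc(O)c(Oc4cc(O)c(O)c(O)c4)c(O)c3)c(O)c2)c(O)c1 | target

Total step count: 14.
Longest linear sequence: 9 steps (steps 1, 2, 5, 6, 10, 11, 12, 13, 14, from compound 1).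

Steps most likely to fail

Step 13. Hydride migration may compete with aryl migration at one or more of the six Criegee adducts, leaving carboxylic acids, or the oxidation may stall part-way and give inseparable mixtures. The fallback sets out from 19 and replaces the hydride competitor by a methyl group, which cannot out-migrate an ortho-oxygenated aryl group. Addition of MeMgBr (THF, −78 °C) to all six aldehydes should give the hexakis(1-hydroxyethyl) compound F1 as a mixture of diastereomers that need not be separated. Dess–Martin periodinane in CH2Cl2 should oxidise it to the hexa-acetyl compound F2. Baeyer–Villiger oxidation of the six aryl methyl ketones with mCPBA and catalytic CF3CO2H in CH2Cl2 should give the hexa-acetate F3. Methanolysis with K2CO3 in MeOH under argon then returns to the route at 21.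

Step 5. Slow coupling of the di-ortho-substituted phenoxide at 80 °C may let exchange of the aryloxy group at ring D C4 or base-induced degradation of the aldehydes take over. The fallback sets out from 5 and moves the C–O bond formation to room temperature. Miyaura borylation (B2pin2, Pd(dppf)Cl2, KOAc, dioxane, 80 °C) should give the pinacol boronate F4. Cleavage of the pinacol ester with NaIO4 and aq. HCl in THF/H2O should give the boronic acid F5. Chan–Lam–Evans coupling of F5 with phenol 9 (Cu(OAc)2, pyridine, 4 Å molecular sieves, CH2Cl2, air, rt) then returns to the route at 10.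

Step 7. The second metalation may go to the C–H between the methoxy group and the masked formyl group instead of the one next to fluorine, or may remain incomplete, giving regioisomeric or mono-formylated material. The fallback sets out from 3 and installs the methoxy group after both formyls are in place. Acetalisation with HC(OMe)3 and catalytic TsOH in MeOH should give the bis(dimethyl acetal) F6, in which fluoride is no longer activated. Methoxylation of the aryl bromide (CuI cat., NaOMe, MeOH/DMF, 100 °C) should give the methoxy bis-acetal F7. Hydrolysis with aq. HCl in THF then returns to the route at 14.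

Further compounds
F1 | step 13 | hexakis(1-hydroxyethyl) analogue of 19 (each CHO replaced by CH(OH)CH3, diastereomer mixture) | COc1cc(C(C)O)c(Oc2cc(C(C)O)c(Oc3cc(OC)cc(OC)c3Oc3cc(C(C)O)c(Oc4cc(OC)c(OC)c(OC)c4)c(C(C)O)c3)c(C(C)O)c2)c(C(C)O)c1
F2 | step 13 | hexa-acetyl analogue of 19 (each CHO replaced by COCH3) | COc1cc(C(C)=O)c(Oc2cc(C(C)=O)c(Oc3cc(OC)cc(OC)c3Oc3cc(C(C)=O)c(Oc4cc(OC)c(OC)c(OC)c4)c(C(C)=O)c3)c(C(C)=O)c2)c(C(C)=O)c1
F3 | step 13 | hexa-acetate of 21 | COc1cc(OC(C)=O)c(Oc2cc(OC(C)=O)c(Oc3cc(OC)cc(OC)c3Oc3cc(OC(C)=O)c(Oc4cc(OC)c(OC)c(OC)c4)c(OC(C)=O)c3)c(OC(C)=O)c2)c(OC(C)=O)c1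
F4 | step 5 | 5-(4,4,5,5-tetramethyl-1,3,2-dioxaborolan-2-yl)-2-(3,4,5-trimethoxyphenoxy)benzene-1,3-dicarbaldehyde | COc1cc(Oc2c(C=O)cc(B3OC(C)(C)C(C)(C)O3)cc2C=O)cc(OC)c1OC
F5 | step 5 | [3,5-diformyl-4-(3,4,5-trimethoxyphenoxy)phenyl]boronic acid | COc1cc(Oc2c(C=O)cc(B(O)O)cc2C=O)cc(OC)c1OC
F6 | step 7 | 5-bromo-1,3-bis(dimethoxymethyl)-2-fluorobenzene | COC(OC)c1cc(Br)cc(C(OC)OC)c1F
F7 | step 7 | 1,3-bis(dimethoxymethyl)-2-fluoro-5-methoxybenzene | COC(OC)c1cc(OC)cc(C(OC)OC)c1F
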